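## The problem

The target 16 is epigallocatechin-(4β→8)-epigallocatechin 3-O-gallate-(4β→8)-epigallocatechin: three flavan-3-ol units joined by two bonds from C4 of one unit to C8 of the next, with the only ester on O3 of the middle unit. Of its eight stereocenters, C2 and C3 of the upper and lower units can be bought as (−)-epigallocatechin, so C4 of the upper unit and C2, C3 and C4 of the middle unit have to be made. In a 2,3-cis unit the C2 aryl group and the C3 oxygen both lie on the α face, so a C4 cation is attacked from the β face, trans to O3. In the middle unit C2 can therefore control C3 (hydrogen delivered to C3 away from the aryl group) and C3 then controls C4, but no neighbouring center controls C2 itself. Each interflavan bond must also go to C8 and not to C6 of the acceptor ring. The pyrogallol and phloroglucinol rings oxidize in base and air, free-phenol flavans epimerize at C2 in base, the gallate ester does not survive hydrides, strong bases or amines, and the interflavan bonds are cleaved by strong acid; the phenols are therefore carried as benzyl ethers and released by neutral hydrogenolysis at the end. The feature that opens the plan is that ring A of the middle unit is a phloroglucinol ring with the upper unit on C8, while ring C atoms C2, C3 and C4 are a three-carbon chain held to ring A only through O1 and C4a; with C3 as an enol gallate, that chain is an α-galloyloxy cinnamaldehyde, which a phenol can take up by condensation at carbon and ring closure at oxygen.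

## Retrosynthesis

16 from 15. Twenty O–benzyl bonds are cut. Benzyl is the one group that covers all eighteen phenols and both secondary alcohols and leaves under neutral conditions that spare the gallate and the diarylmethine interflavan bonds. The forward reaction only has to run to completion.

15 from 14 and 3. The C4–C8 bond between the middle and lower units and the C3–H bond of the middle unit are cut, which leads back to the flav-3-en-3-yl gallate 14 and hexabenzyl epigallocatechin 3. The usual cut at this bond needs a 4-alkoxy leaving group on the middle unit, and so a benzylic oxidation of a dimer. Here the enol gallate is a latent form of the same C4 cation, reached by protonation. The precursor lacks a third of the mass and two stereocenters. The forward reaction must protonate C3 on the face away from the C2 aryl group, add C8 of 3 to C4 trans to the gallate, and leave the first interflavan bond intact.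

14 from 6 and 11 (key disconnection). C4–C4a and O1–C2 of the middle unit are cut, giving phenol 6 and the achiral enal 11. Cutting the upper interflavan bond of 14 instead would leave a 3-acyloxychromene monomer that still needs a synthesis of its own, whereas this cut uses the phloroglucinol pattern directly. Phenol 6 is chosen with the other two ring A oxygens as benzyl ethers: only one hydroxyl can then become O1, which fixes the 4→8 constitution, only one ring carbon has a free ortho hydroxyl, so a second annulation is impossible, and no protecting-group change is needed later. The condensation is promoted by PhB(OH)2 and not by an amine, because the enol gallate is an acyl donor. The forward reaction has to set C2, the one center without a neighbour to guide it; the plan relies on the reversibility of the oxa-6π ring closure, so the two C2 epimers, which are diastereomers, interconvert on heating, the wanted one is separated and the other recycled.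

6 from 4 and 5. The aryl–C4 bond of the upper unit is cut to the C4-activated flavan 4 and commercial 3,5-bis(benzyloxy)phenol 5. A Friedel–Crafts reaction of the flavan-4-yl cation on a phloroglucinol-type ring is the standard way to this bond. Using the dibenzyl ether 5 and not the parent triol saves a selective silylation and a later desilylation. The forward reaction has to attack the carbon ortho to the free hydroxyl and come in from the β face.

4 from 3, 3 from 2, 2 from 1. The C4–O bond is cut (DDQ oxidation in the presence of 2-ethoxyethanol), then six benzyl ethers in two stages, back to (−)-epigallocatechin 1. Compound 3 serves twice: as the precursor of the upper unit and as the lower-unit nucleophile.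

11 from 10, 10 from 8 and 9, 8 from 7. The enal is traced to the propargylic ester 10 by a 1,2-acyloxy shift with oxidation of the resulting carbenoid, catalysed by cationic monovalent gold from (IPr)AuCl and AgSbF6. This builds the enol ester and the formyl group under neutral, non-nucleophilic conditions. A crossed aldol condensation would be the neighbouring route, but it needs an amine or base in the presence of two transferable esters. Ester 10 comes from the alcohol 8 and acid 9, and 8 from aldehyde 7 and ethynylmagnesium bromide.

## Roads not taken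

Alternative 1: The cut is C4–C4a of the middle unit. A C3–C4 epoxide hangs from the ring A oxygen through C2 and carries the lower unit on C4; BF3·OEt2 lets the ring A carbon ortho to the ether oxygen open it at the benzylic carbon with inversion, giving A1 with a free 3-hydroxyl.
- Merits: C3 and C4 come from an asymmetric epoxidation and C2 from the ether-forming step, so all three centers of the middle ring are under reagent control. The single free hydroxyl of A1 takes the gallate without competition.
- Weak points: the epoxide carbon that is opened is benzylic to a ring with two ortho oxygens and is likely to ionize before it is attacked, which erodes the stereospecificity. The aryl ether at the benzylic C2 must be made with clean inversion. A1 has no upper unit, which then has to be placed on one of three free ring A carbons. The lower unit must be carried through a long linear sequence (C8 functionalization, olefination, epoxidation, etherification).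
- Comparison: this road is better on C2, which the chosen plan sets only by equilibration and separation. The chosen plan sets against it three convergent C–C bond formations, a 4→8 upper bond fixed by construction, and a gallate that arrives with the three-carbon unit.

Alternative 2: Three bonds of ring A of the lower unit are cut (C8a–C8, C6–C7, C4a–C8a). A siloxyalkyne on C4 of an upper dimer is heated with a cyclobutenone: vinylketene formation, [2+2] addition, 4π opening and 6π closure give the phenol A2, whose ring C is closed afterwards (Danheiser benzannulation).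
- Merits: the lower interflavan bond cannot go to C6, and the crowded aryl–C4 bond is not made by an intermolecular Friedel–Crafts reaction.
- Weak points: the upper dimer must first be built by other means, so the middle unit is not addressed. A2 carries silyl ethers where the gallate and free phenols must end up, so the ester goes on late. C2 and C3 of the lower unit are made from scratch instead of bought. Ring C still has to be closed at a benzylic carbon. It is by far the longest of the four routes.
- Comparison: it answers the C8 against C6 question, which the chosen plan leaves to the known C8 preference of 5,7-di-O-benzyl flavans. The chosen plan sets against it the use of the natural monomer for four stereocenters and a much shorter sequence.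

Alternative 3: C4–C4a of the middle unit and the C4–C8 bond to the lower unit are both cut at an acetal carbon. TMSOTf ionizes a dimethyl acetal on an open-chain aryl ether, ring A closes ring C, and the resulting 4-methoxyflavan gallate ionizes again and is captured by the lower unit to give A3, which is the same structure as 15.
- Merits: C2 and C3 are set in the open chain under reagent control. The second half is established 4-alkoxyflavan chemistry with gallate participation. Two C–C bonds form in one flask.
- Weak points: the precursor needs an aryl ether between the hindered phenol of the upper-unit adduct and a configurationally defined benzylic carbon, next to a gallate-bearing carbon and an acetal. Ionization, elimination and acyl migration all compete there, and the same benzylic ether can ionize under TMSOTf. The lower unit may also trap the oxocarbenium ion before ring closure.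
- Comparison: this road is at least as good on C2 and better in that its last C–C bond formation is known chemistry, whereas step 9 of the chosen plan is not. The chosen plan sets against it a three-step achiral three-carbon unit, no stereospecific etherification of a hindered phenol, and an O1–C2 bond made by a pericyclic step.

Key step: step 8

Assumption: 1, 5, 7 and 9 are taken as purchasable (9 is otherwise two steps from gallic acid). Compounds 8 and 10 are used as racemates, because their stereocenter disappears in step 7.

## Route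

Step 1
Reactants: 1 (−)-epigallocatechin
Product: 2 5,7,3′,4′,5′-penta-O-benzyl-(−)-epigallocatechin
Conditions: BnBr (5.5 equiv), K2CO3, DMF, 0 °C to rt, argon
Reagents that add atoms: benzyl bromide, BrCc1ccccc1
Why: Williamson etherification of the five phenols; carbonate does not deprotonate the secondary alcohol, and mild base with exclusion of air avoids pyrogallol oxidation and C2 epimerization.

Step 2
Reactants: 2 5,7,3′,4′,5′-penta-O-benzyl-(−)-epigallocatechin
Product: 3 3,5,7,3′,4′,5′-hexa-O-benzyl-(−)-epigallocatechin
Conditions: NaH, BnBr, n-Bu4NI (cat.), DMF, 0 °C to rt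
Reagents that add atoms: benzyl bromide, BrCc1ccccc1
Why: Williamson etherification of the remaining 3-hydroxyl; with no free phenol left there is no quinone methide path to C2 epimerization, and the 3-benzyl ether keeps the alcohol from binding the boronic acid in step 8.

Step 3
Reactants: 3 3,5,7,3′,4′,5′-hexa-O-benzyl-(−)-epigallocatechin
Product: 4 (2R,3R,4S)-4-(2-ethoxyethoxy)-3,5,7,3′,4′,5′-hexa-O-benzylepigallocatechin (4β-alkoxy)
Conditions: DDQ (2 equiv), 2-ethoxyethanol, CH2Cl2, rt
Reagents that add atoms: 2-ethoxyethanol, CCOCCO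
Why: Benzylic oxidation by hydride abstraction at C4 (cation stabilized by O1, O5 and O7), an established activation of benzylated flavan-3-ols; the alcohol adds from the β face, trans to the 3-benzyloxy and 2-aryl groups.

Step 4
Reactants: 4 (2R,3R,4S)-4-(2-ethoxyethoxy)-3,5,7,3′,4′,5′-hexa-O-benzylepigallocatechin; 5 3,5-bis(benzyloxy)phenol
Product: 6 3,5-bis(benzyloxy)-2-(3,5,7,3′,4′,5′-hexa-O-benzylepigallocatechin-4β-yl)phenol
Conditions: TMSOTf (0.2 equiv), phenol in fourfold excess, CH2Cl2, −78 to −40 °C
Reagents that add atoms: none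
Why: Friedel–Crafts alkylation by the flavan-4-yl cation; the ring carbon of 5 ortho to the free hydroxyl is the less hindered activated position (as in acid-catalysed C-alkylations of this phenol by allylic cations), and attack from the β face, away from the 3-benzyloxy and 2-aryl groups, sets C4 of the upper unit.

Step 5
Reactants: 7 3,4,5-tris(benzyloxy)benzaldehyde
Product: 8 (±)-1-[3,4,5-tris(benzyloxy)phenyl]prop-2-yn-1-ol
Conditions: HC≡CMgBr, THF, 0 °C
Reagents that add atoms: ethynylmagnesium bromide, C#C[Mg]Br
Why: Grignard addition to a non-enolizable aldehyde; the racemic carbinol center is erased in step 7.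

Step 6
Reactants: 8 (±)-1-[3,4,5-tris(benzyloxy)phenyl]prop-2-yn-1-ol; 9 3,4,5-tris(benzyloxy)benzoic acid
Product: 10 (±)-1-[3,4,5-tris(benzyloxy)phenyl]prop-2-yn-1-yl 3,4,5-tris(benzyloxy)benzoate
Conditions: DCC, DMAP (cat.), CH2Cl2, 0 °C to rt
Reagents that add atoms: none
Why: Steglich esterification of a secondary alcohol under neutral conditions that do not ionize the benzylic propargylic position.

Step 7
Reactants: 10 (±)-1-[3,4,5-tris(benzyloxy)phenyl]prop-2-yn-1-yl 3,4,5-tris(benzyloxy)benzoate
Product: 11 (Z)-2-[3,4,5-tris(benzyloxy)benzoyloxy]-3-[3,4,5-tris(benzyloxy)phenyl]propenal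
Conditions: (IPr)AuCl (5 mol%; IPr = 1,3-bis(2,6-diisopropylphenyl)imidazol-2-ylidene), AgSbF6 (5 mol%), Ph2SO (2 equiv), CH2Cl2, rt
Reagents that add atoms: diphenyl sulfoxide, O=S(c1ccccc1)c1ccccc1
Why: Cationic monovalent gold activates the terminal alkyne, the ester moves by a Rautenstrauch-type 1,2-acyloxy shift to a vinyl gold carbenoid, and the sulfoxide transfers oxygen to the carbenoid carbon to give the formyl group; the Z isomer (aryl trans to formyl) is the less strained one, and either isomer should lead to the same chromene.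

Step 8
Reactants: 6 3,5-bis(benzyloxy)-2-(3,5,7,3′,4′,5′-hexa-O-benzylepigallocatechin-4β-yl)phenol; 11 (Z)-2-[3,4,5-tris(benzyloxy)benzoyloxy]-3-[3,4,5-tris(benzyloxy)phenyl]propenal
Product: 14 (2R)-5,7-bis(benzyloxy)-8-(hexa-O-benzylepigallocatechin-4β-yl)-2-[3,4,5-tris(benzyloxy)phenyl]-2H-chromen-3-yl 3,4,5-tris(benzyloxy)benzoate, via benzodioxaborin adduct 12 (not isolated), via ortho-quinone methide 13 (not isolated)
Conditions: PhB(OH)2 (1.2 equiv), AcOH (cat.), toluene, 110 °C, Dean–Stark; C2 epimers separated on silica, the 2S epimer reheated in toluene (110 °C) and recycled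
Reagents that add atoms: none
Why: Proposed new method: the phenol of 6 should form an aryl boronate with PhB(OH)2, which delivers the aldehyde carbon of 11 through a six-membered transition state to the only ring carbon ortho to that oxygen and gives dioxaborin 12; loss of PhBO on heating unveils ortho-quinone methide 13, a 1-oxatriene whose disrotatory oxa-6π electrocyclization forms O1–C2 and restores the aromatic ring. The closest known reaction type is the PhB(OH)2- or amine-promoted condensation of phenols and phloroglucinols with enals to 2H-chromenes; an α-acyloxy enal and a phenol carrying a flavan unit have not been used in it. Ring C of the middle unit closes by a thermal six-electron electrocyclization over six atoms, C4–C4a coming from the condensation and O1–C2 from the ring closure. C2 is the only new stereocenter; the ring closure should be reversible at 110 °C, so the two C2 epimers, which are diastereomers because of the upper unit beside O1, equilibrate, the 2R epimer is separated and the 2S epimer goes back into the equilibration. The step needs attack at the carbon between the hydroxyl and a benzyloxy group and not at the carbon between two benzyloxy groups, 1,2- and not 1,4-addition to the enal, and survival of the enol gallate. The boronate template secures the first two, the single free hydroxyl decides which oxygen becomes O1 and so fixes the 4→8 constitution, and the absence of amines protects the acyl donor.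

Step 9
Reactants: 14 (2R)-5,7-bis(benzyloxy)-8-(hexa-O-benzylepigallocatechin-4β-yl)-2-[3,4,5-tris(benzyloxy)phenyl]-2H-chromen-3-yl 3,4,5-tris(benzyloxy)benzoate; 3 3,5,7,3′,4′,5′-hexa-O-benzyl-(−)-epigallocatechin
Product: 15 icosa-O-benzyl epigallocatechin-(4β→8)-epigallocatechin 3-O-gallate-(4β→8)-epigallocatechin
Conditions: CF3CO2H (10 equiv), flavan nucleophile in threefold excess, CH2Cl2, −20 to 0 °C; then aq NaHCO3
Reagents that add atoms: none
Why: Proposed new method: the acid should protonate the enol gallate at C3 on the face opposite the pseudoaxial C2 aryl group (giving the 2,3-cis gallate), because this forms a 2,4,6-trioxygenated benzylic cation at C4 that the gallate carbonyl bridges on the α face as a dioxolanylium ion; C8 of 3 then attacks C4 from the β face, trans to the gallate. The closest known reaction types are the acid-promoted hydroarylation of flav-3-enes by phenols and the 4-arylation of 3-acyloxyflavan-4-yl cations made from 4-alkoxy precursors, which is 3,4-trans selective through the same participation and C8 selective on 5,7-di-O-benzyl flavans. A Friedel–Crafts alkylation started by protonation of an enol ester has not been shown in this series.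

Step 10
Reactants: 15 icosa-O-benzyl epigallocatechin-(4β→8)-epigallocatechin 3-O-gallate-(4β→8)-epigallocatechin
Product: 16 epigallocatechin-(4β→8)-epigallocatechin 3-O-gallate-(4β→8)-epigallocatechin
Conditions: H2 (1 atm), Pd(OH)2/C, THF/MeOH/H2O, rt
Reagents that add atoms: none
Why: Hydrogenolysis of the twenty benzyl ethers under neutral conditions, the usual last step for benzylated procyanidin gallates; the aryl ester and the diarylmethine interflavan bonds are not cleaved and no stereocenter is touched.

## Compound list

1 | (−)-epigallocatechin, (2R,3R) | Oc1cc(O)c2c(c1)O[C@H](c1cc(O)c(O)c(O)c1)[C@H](O)C2 | starting material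
2 | 5,7,3′,4′,5′-penta-O-benzyl-(−)-epigallocatechin, (2R,3R), free 3-OH | C1c2c(OCc9ccccc9)cc(OCc9ccccc9)cc2O[C@H](c5cc(OCc9ccccc9)c(OCc9ccccc9)c(OCc9ccccc9)c5)[C@@H]1O | intermediate
3 | 3,5,7,3′,4′,5′-hexa-O-benzyl-(−)-epigallocatechin, (2R,3R) | C1c2c(OCc9ccccc9)cc(OCc9ccccc9)cc2O[C@H](c5cc(OCc9ccccc9)c(OCc9ccccc9)c(OCc9ccccc9)c5)[C@@H]1OCc9ccccc9 | intermediate
4 | (2R,3R,4S)-4-(2-ethoxyethoxy)-3,5,7,3′,4′,5′-hexa-O-benzylepigallocatechin (4β-alkoxy, trans to 3-OBn) | CCOCCO[C@H]3c4c(OCc9ccccc9)cc(OCc9ccccc9)cc4O[C@H](c5cc(OCc9ccccc9)c(OCc9ccccc9)c(OCc9ccccc9)c5)[C@@H]3OCc9ccccc9 | intermediate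
5 | 3,5-bis(benzyloxy)phenol | Oc1cc(OCc9ccccc9)cc(OCc9ccccc9)c1 | starting material
6 | 3,5-bis(benzyloxy)-2-(3,5,7,3′,4′,5′-hexa-O-benzylepigallocatechin-4β-yl)phenol (flavan unit 2R,3R, aryl at C4 trans to 3-OBn) | Oc1cc(OCc9ccccc9)cc(OCc9ccccc9)c1[C@H]3c4c(OCc9ccccc9)cc(OCc9ccccc9)cc4O[C@H](c5cc(OCc9ccccc9)c(OCc9ccccc9)c(OCc9ccccc9)c5)[C@@H]3OCc9ccccc9 | intermediate
7 | 3,4,5-tris(benzyloxy)benzaldehyde | O=Cc1cc(OCc9ccccc9)c(OCc9ccccc9)c(OCc9ccccc9)c1 | starting material
8 | (±)-1-[3,4,5-tris(benzyloxy)phenyl]prop-2-yn-1-ol | OC(C#C)c1cc(OCc9ccccc9)c(OCc9ccccc9)c(OCc9ccccc9)c1 | intermediate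
9 | 3,4,5-tris(benzyloxy)benzoic acid | OC(=O)c1cc(OCc9ccccc9)c(OCc9ccccc9)c(OCc9ccccc9)c1 | starting material
10 | (±)-1-[3,4,5-tris(benzyloxy)phenyl]prop-2-yn-1-yl 3,4,5-tris(benzyloxy)benzoate | C#CC(OC(=O)c1cc(OCc9ccccc9)c(OCc9ccccc9)c(OCc9ccccc9)c1)c1cc(OCc9ccccc9)c(OCc9ccccc9)c(OCc9ccccc9)c1 | intermediate
11 | (Z)-2-[3,4,5-tris(benzyloxy)benzoyloxy]-3-[3,4,5-tris(benzyloxy)phenyl]propenal | O=C/C(OC(=O)c1cc(OCc9ccccc9)c(OCc9ccccc9)c(OCc9ccccc9)c1)=C/c1cc(OCc9ccccc9)c(OCc9ccccc9)c(OCc9ccccc9)c1 | intermediate
12 | 2-phenyl-4H-1,3,2-benzodioxaborin from 6 and 11: boron bridges the former phenol oxygen and the former aldehyde oxygen, C4 of the dioxaborin carries the (Z)-1-galloyloxy-2-arylvinyl group (both epimers at that carbon) | c8ccccc8B1Oc2c([C@H]3c4c(OCc9ccccc9)cc(OCc9ccccc9)cc4O[C@H](c5cc(OCc9ccccc9)c(OCc9ccccc9)c(OCc9ccccc9)c5)[C@@H]3OCc9ccccc9)c(OCc9ccccc9)cc(OCc9ccccc9)c2C(O1)/C(OC(=O)c7cc(OCc9ccccc9)c(OCc9ccccc9)c(OCc9ccccc9)c7)=C/c6cc(OCc9ccccc9)c(OCc9ccccc9)c(OCc9ccccc9)c6 | intermediate (not isolated)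
13 | ortho-quinone methide (1-oxatriene): 3,5-bis(benzyloxy)-2-(flavan-4β-yl)cyclohexa-2,4-dienone with a (Z)-exocyclic 2-galloyloxy-3-arylallylidene group at C6 | O=C1C([C@H]3c4c(OCc9ccccc9)cc(OCc9ccccc9)cc4O[C@H](c5cc(OCc9ccccc9)c(OCc9ccccc9)c(OCc9ccccc9)c5)[C@@H]3OCc9ccccc9)=C(OCc9ccccc9)C=C(OCc9ccccc9)/C1=C/C(OC(=O)c7cc(OCc9ccccc9)c(OCc9ccccc9)c(OCc9ccccc9)c7)=C/c6cc(OCc9ccccc9)c(OCc9ccccc9)c(OCc9ccccc9)c6 | intermediate (not isolated)
14 | (2R)-5,7-bis(benzyloxy)-8-(hexa-O-benzylepigallocatechin-4β-yl)-2-[3,4,5-tris(benzyloxy)phenyl]-2H-chromen-3-yl 3,4,5-tris(benzyloxy)benzoate | O=C(OC1=Cc2c(OCc9ccccc9)cc(OCc9ccccc9)c([C@H]3c4c(OCc9ccccc9)cc(OCc9ccccc9)cc4O[C@H](c5cc(OCc9ccccc9)c(OCc9ccccc9)c(OCc9ccccc9)c5)[C@@H]3OCc9ccccc9)c2O[C@@H]1c6cc(OCc9ccccc9)c(OCc9ccccc9)c(OCc9ccccc9)c6)c7cc(OCc9ccccc9)c(OCc9ccccc9)c(OCc9ccccc9)c7 | intermediate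
15 | icosa-O-benzyl epigallocatechin-(4β→8)-epigallocatechin 3-O-gallate-(4β→8)-epigallocatechin | O=C(O[C@@H]1[C@@H](c2c(OCc9ccccc9)cc(OCc9ccccc9)c3c2O[C@H](c2cc(OCc9ccccc9)c(OCc9ccccc9)c(OCc9ccccc9)c2)[C@H](OCc9ccccc9)C3)c2c(OCc9ccccc9)cc(OCc9ccccc9)c([C@H]3c4c(OCc9ccccc9)cc(OCc9ccccc9)cc4O[C@H](c4cc(OCc9ccccc9)c(OCc9ccccc9)c(OCc9ccccc9)c4)[C@@H]3OCc9ccccc9)c2O[C@@H]1c1cc(OCc9ccccc9)c(OCc9ccccc9)c(OCc9ccccc9)c1)c1cc(OCc9ccccc9)c(OCc9ccccc9)c(OCc9ccccc9)c1 | intermediate
16 | epigallocatechin-(4β→8)-epigallocatechin 3-O-gallate-(4β→8)-epigallocatechin (CNP0278699.1) | O=C(O[C@@H]1[C@@H](c2c(O)cc(O)c3c2O[C@H](c2cc(O)c(O)c(O)c2)[C@H](O)C3)c2c(O)cc(O)c([C@H]3c4c(O)cc(O)cc4O[C@H](c4cc(O)c(O)c(O)c4)[C@@H]3O)c2O[C@@H]1c1cc(O)c(O)c(O)c1)c1cc(O)c(O)c(O)c1 | target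

## Step count and least certain steps

Total step count: 10. Longest linear sequence: 7 steps (1, 2, 3, 4, 8, 9, 10, from compound 1); the enal arm is 3 steps (5, 6, 7).

**Step 8 (key step, proposed new method).** The most likely failure is insufficient or wrong-sense control of the C2 configuration in the reversible ring closure, since the only bias is the distant upper unit and its direction cannot be predicted. Lesser risks are acyl transfer from the enol gallate to the phenol and slow condensation at the crowded phenol. The fallback takes C2 from the natural monomer and uses known reactions only, setting out from 2, 4 and 9 and returning at 14. Compounds 4 and 2 are coupled (TMSOTf, CH2Cl2, −78 °C, Friedel–Crafts at C8 of 2) to the benzylated epigallocatechin-(4β→8)-epigallocatechin dimer with one free 3-hydroxyl F1. Dess–Martin periodinane oxidizes that alcohol to the flavan-3-one F2. Kinetic deprotonation of the C4 methylene with KN(SiMe3)2 (THF, −78 °C) and O-acylation of the enolate with 3,4,5-tris(benzyloxy)benzoyl chloride F3 (from 9 with oxalyl chloride and catalytic DMF) gives 14. The point to watch there is enolization toward C2.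

**Step 9 (proposed new method).** The most likely failures are poor facial selectivity in the protonation of C3, which is reversible so that the product ratio depends on which cation is trapped faster, and acid cleavage of the existing interflavan bond before the enol ester reacts. The fallback sets out from 14 and returns at 15 by known reactions. Homogeneous hydrogenation ([Ir(cod)(PCy3)(py)]PF6, H2, CH2Cl2) adds hydrogen to the enol ester from the face away from the C2 aryl group and gives the benzylated epigallocatechin-(4β→8)-epigallocatechin 3-O-gallate dimer F4. The same compound can also be made by esterifying F1 with 9, which takes C3 from the natural unit. DDQ and 2-ethoxyethanol oxidize the only ring methylene left, C4 of the gallate unit, to the 4β-(2-ethoxyethoxy) dimer F5. TMSOTf and 3 then give 15 with gallate participation.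

**Step 7.** The vinyl gold carbenoid may be diverted before the sulfoxide reaches it, by cyclization onto the electron-rich aryl ring to an indene or by ionization of the benzylic ester. The fallback sets out from 9 and 7 and returns at 11. Acid 9 is esterified with 2,2-dimethoxyethanol (DCC, DMAP) to 2,2-dimethoxyethyl 3,4,5-tris(benzyloxy)benzoate F6. Aqueous CF3CO2H in CH2Cl2 unmasks 2-oxoethyl 3,4,5-tris(benzyloxy)benzoate F7. F7 is added slowly to 7 with pyrrolidine and benzoic acid as catalysts, and the crossed aldol condensation gives 11.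

**Step 4.** The cation may attack the ring carbon between the two benzyloxy groups, or alkylate 5 twice. The fallback removes the regiochemical question by using a symmetric nucleophile; it sets out from 4 and returns at 14. Compound 4 and excess commercial phloroglucinol (TMSOTf, THF/CH2Cl2) give the single phloroglucinol adduct F8. TIPSCl and imidazole silylate the unhindered para hydroxyl to the triisopropylsilyl ether F9. The annulation of step 8 with one equivalent of 11 gives the 5-silyloxy-7-hydroxy chromenyl gallate F10, in which only the oxygen beside C8 can close. n-Bu4NF buffered with AcOH gives the 5,7-dihydroxy chromenyl gallate F11, and BnBr with K2CO3 in acetone gives 14. The extra risks are a second annulation at the free 7-hydroxyl and loss of the enol ester during the benzylation.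

## Further compounds

F1 | step 8 | benzylated epigallocatechin-(4β→8)-epigallocatechin, upper unit hexabenzyl, lower unit pentabenzyl with free 3-OH | O[C@@H]1Cc2c(OCc9ccccc9)cc(OCc9ccccc9)c([C@H]3c4c(OCc9ccccc9)cc(OCc9ccccc9)cc4O[C@H](c5cc(OCc9ccccc9)c(OCc9ccccc9)c(OCc9ccccc9)c5)[C@@H]3OCc9ccccc9)c2O[C@@H]1c6cc(OCc9ccccc9)c(OCc9ccccc9)c(OCc9ccccc9)c6
F2 | step 8 | flavan-3-one of F1 (ketone at C3 of the lower unit, 2R) | O=C1Cc2c(OCc9ccccc9)cc(OCc9ccccc9)c([C@H]3c4c(OCc9ccccc9)cc(OCc9ccccc9)cc4O[C@H](c5cc(OCc9ccccc9)c(OCc9ccccc9)c(OCc9ccccc9)c5)[C@@H]3OCc9ccccc9)c2O[C@@H]1c6cc(OCc9ccccc9)c(OCc9ccccc9)c(OCc9ccccc9)c6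
F3 | step 8 | 3,4,5-tris(benzyloxy)benzoyl chloride | O=C(Cl)c1cc(OCc9ccccc9)c(OCc9ccccc9)c(OCc9ccccc9)c1
F4 | step 9 | benzylated epigallocatechin-(4β→8)-epigallocatechin 3-O-gallate dimer (gallate unit 2R,3R, C4 unsubstituted) | O=C(O[C@@H]1Cc2c(OCc9ccccc9)cc(OCc9ccccc9)c([C@H]3c4c(OCc9ccccc9)cc(OCc9ccccc9)cc4O[C@H](c5cc(OCc9ccccc9)c(OCc9ccccc9)c(OCc9ccccc9)c5)[C@@H]3OCc9ccccc9)c2O[C@@H]1c6cc(OCc9ccccc9)c(OCc9ccccc9)c(OCc9ccccc9)c6)c7cc(OCc9ccccc9)c(OCc9ccccc9)c(OCc9ccccc9)c7
F5 | step 9 | 4β-(2-ethoxyethoxy) derivative of F4 (alkoxy group on C4 of the gallate unit, trans to the gallate) | O=C(O[C@@H]1[C@@H](OCCOCC)c2c(OCc9ccccc9)cc(OCc9ccccc9)c([C@H]3c4c(OCc9ccccc9)cc(OCc9ccccc9)cc4O[C@H](c5cc(OCc9ccccc9)c(OCc9ccccc9)c(OCc9ccccc9)c5)[C@@H]3OCc9ccccc9)c2O[C@@H]1c6cc(OCc9ccccc9)c(OCc9ccccc9)c(OCc9ccccc9)c6)c7cc(OCc9ccccc9)c(OCc9ccccc9)c(OCc9ccccc9)c7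
F6 | step 7 | 2,2-dimethoxyethyl 3,4,5-tris(benzyloxy)benzoate | COC(OC)COC(=O)c1cc(OCc9ccccc9)c(OCc9ccccc9)c(OCc9ccccc9)c1
F7 | step 7 | 2-oxoethyl 3,4,5-tris(benzyloxy)benzoate | O=CCOC(=O)c1cc(OCc9ccccc9)c(OCc9ccccc9)c(OCc9ccccc9)c1
F8 | step 4 | 2-(hexa-O-benzylepigallocatechin-4β-yl)benzene-1,3,5-triol | Oc1cc(O)cc(O)c1[C@H]3c4c(OCc9ccccc9)cc(OCc9ccccc9)cc4O[C@H](c5cc(OCc9ccccc9)c(OCc9ccccc9)c(OCc9ccccc9)c5)[C@@H]3OCc9ccccc9
F9 | step 4 | 2-(hexa-O-benzylepigallocatechin-4β-yl)-5-(triisopropylsilyloxy)benzene-1,3-diol | Oc1cc(O[Si](C(C)C)(C(C)C)C(C)C)cc(O)c1[C@H]3c4c(OCc9ccccc9)cc(OCc9ccccc9)cc4O[C@H](c5cc(OCc9ccccc9)c(OCc9ccccc9)c(OCc9ccccc9)c5)[C@@H]3OCc9ccccc9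
F10 | step 4 | (2R)-7-hydroxy-5-(triisopropylsilyloxy) analogue of 14 | O=C(OC1=Cc2c(O[Si](C(C)C)(C(C)C)C(C)C)cc(O)c([C@H]3c4c(OCc9ccccc9)cc(OCc9ccccc9)cc4O[C@H](c5cc(OCc9ccccc9)c(OCc9ccccc9)c(OCc9ccccc9)c5)[C@@H]3OCc9ccccc9)c2O[C@@H]1c6cc(OCc9ccccc9)c(OCc9ccccc9)c(OCc9ccccc9)c6)c7cc(OCc9ccccc9)c(OCc9ccccc9)c(OCc9ccccc9)c7
F11 | step 4 | (2R)-5,7-dihydroxy analogue of 14 | O=C(OC1=Cc2c(O)cc(O)c([C@H]3c4c(OCc9ccccc9)cc(OCc9ccccc9)cc4O[C@H](c5cc(OCc9ccccc9)c(OCc9ccccc9)c(OCc9ccccc9)c5)[C@@H]3OCc9ccccc9)c2O[C@@H]1c6cc(OCc9ccccc9)c(OCc9ccccc9)c(OCc9ccccc9)c6)c7cc(OCc9ccccc9)c(OCc9ccccc9)c(OCc9ccccc9)c7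
A1 | alternative 1 | benzylated epigallocatechin-(4β→8)-epigallocatechin with a free 3-hydroxyl in the upper ring | O[C@@H]1[C@@H](c2c(OCc9ccccc9)cc(OCc9ccccc9)c3c2O[C@H](c2cc(OCc9ccccc9)c(OCc9ccccc9)c(OCc9ccccc9)c2)[C@H](OCc9ccccc9)C3)c2c(OCc9ccccc9)cc(OCc9ccccc9)cc2O[C@@H]1c1cc(OCc9ccccc9)c(OCc9ccccc9)c(OCc9ccccc9)c1
A2 | alternative 2 | benzannulation product: benzylated upper dimer (3-O-TBS on the middle unit) carrying on C4 the new lower ring A as a free C8a phenol with two silyl ethers and the acetonide side chain | CC(C)(C)[Si](C)(C)O[C@@H]1[C@@H](c2c(O[Si](C(C)C)(C(C)C)C(C)C)cc(O[Si](C(C)C)(C(C)C)C(C)C)c(C[C@H]3OC(C)(C)O[C@@H]3c4cc(OCc9ccccc9)c(OCc9ccccc9)c(OCc9ccccc9)c4)c2O)c2c(OCc9ccccc9)cc(OCc9ccccc9)c([C@H]3c4c(OCc9ccccc9)cc(OCc9ccccc9)cc4O[C@H](c4cc(OCc9ccccc9)c(OCc9ccccc9)c(OCc9ccccc9)c4)[C@@H]3OCc9ccccc9)c2O[C@@H]1c1cc(OCc9ccccc9)c(OCc9ccccc9)c(OCc9ccccc9)c1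
A3 | alternative 3 | icosa-O-benzyl trimer, identical with 15 | O=C(O[C@@H]1[C@@H](c2c(OCc9ccccc9)cc(OCc9ccccc9)c3c2O[C@H](c2cc(OCc9ccccc9)c(OCc9ccccc9)c(OCc9ccccc9)c2)[C@H](OCc9ccccc9)C3)c2c(OCc9ccccc9)cc(OCc9ccccc9)c([C@H]3c4c(OCc9ccccc9)cc(OCc9ccccc9)cc4O[C@H](c4cc(OCc9ccccc9)c(OCc9ccccc9)c(OCc9ccccc9)c4)[C@@H]3OCc9ccccc9)c2O[C@@H]1c1cc(OCc9ccccc9)c(OCc9ccccc9)c(OCc9ccccc9)c1)c1cc(OCc9ccccc9)c(OCc9ccccc9)c(OCc9ccccc9)c1
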